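**Retrosynthetic overview**
1. Target ⇒ its 2',5'-bis(benzyl) ether. The air- and acid-sensitive hydroquinone is unmasked last, by neutral hydrogenolysis.
2. Bis(benzyl) trans-isoflavan-4-ol ⇒ acyclic (E)-cinnamyl aryl ether. One chiral λ3-iodane cascade closes ring C (C4–C4a), shifts ring B from C4 to C3 through a phenonium ion, and puts water on C4. Both stereocentres arise here.
3. Cinnamyl ether ⇒ propargyl ether of 2,3,4-trimethoxyphenol plus an iodinated ring B block, joined by hydroboration/Suzuki–Miyaura coupling.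
4. Both tetraoxygenated arenes ⇒ one common 2,3-dimethoxyhydroquinone ⇒ veratrole (double directed ortho-metalation/borylation/oxidation) ⇒ catechol. The three-carbon bridge is propargyl bromide.
5. Ring order: rings A and B are carried in from catechol. Ring C is the only ring built, in the key step.

**Structure check:** the target is the trans isomer, (3S,4R)-3-(2,5-dihydroxy-3,4-dimethoxyphenyl)-6,7,8-trimethoxychroman-4-ol.

**Reagent of step 8** (not numbered, leaves no atoms in the product): the "(R,R)-iodane" is dimethyl (2R,2'R)-2,2'-{[2-(diacetoxy-λ3-iodanyl)-1,3-phenylene]bis(oxy)}dipropanoate. SMILES: CC(=O)OI(OC(C)=O)c1c(O[C@H](C)C(=O)OC)cccc1O[C@H](C)C(=O)OC. It is a known reagent made from 2-iodoresorcinol and methyl (S)-lactate.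

**Assumption:** the (R,R)-iodane is taken to attack the Si face of the CH2-bearing alkene carbon of 12. If the sense of induction proves opposite, the (S,S)-iodane from methyl (R)-lactate is used and nothing else changes.

**Step 1**
Reactants: 1 catechol
Product: 2 veratrole (1,2-dimethoxybenzene)
Conditions: MeI (2.5 equiv), K2CO3, acetone, reflux
Reagents that add atoms: iodomethane, CI
Why: Double Williamson etherification of two acidic phenols with an unhindered SN2 electrophile; no stereocentre.

**Step 2**
Reactants: 2 veratrole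
Product: 5 2,3-dimethoxybenzene-1,4-diol (2,3-dimethoxyhydroquinone), via 3,6-dilithioveratrole 3 (not isolated), via bis(dimethoxyboryl)veratrole 4 (not isolated)
Conditions: n-BuLi (3 equiv), TMEDA, Et2O/hexane, rt → reflux; B(OMe)3, −78 °C → rt; H2O2, AcOH, 0 °C, N2
Reagents that add atoms: hydrogen peroxide, OO
Why: Double directed ortho-metalation, in which each methoxy group steers n-BuLi/TMEDA to its free ortho position (C3 and C6), followed by borylation and position-retentive boron-to-oxygen oxidation, gives the 1,2,3,4-tetraoxygenated ring; no stereocentre.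

**Step 3**
Reactants: 5 2,3-dimethoxyhydroquinone
Product: 6 2,3,4-trimethoxyphenol
Conditions: 5 (2 equiv), MeI (1 equiv), K2CO3 (1 equiv), acetone, N2, reflux; excess 5 recovered and fed to step 5
Reagents that add atoms: iodomethane, CI
Why: Statistical mono-Williamson methylation of a symmetric diol, made selective by running the diol in excess; the two hydroxyls are equivalent, so only one mono-ether can form.

**Step 4**
Reactants: 6 2,3,4-trimethoxyphenol; 7 propargyl bromide
Product: 8 1,2,3-trimethoxy-4-(prop-2-yn-1-yloxy)benzene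
Conditions: K2CO3, DMF, rt
Reagents that add atoms: none
Why: Williamson etherification of the single phenol with a primary propargylic bromide; no stereocentre.

**Step 5**
Reactants: 5 2,3-dimethoxyhydroquinone
Product: 9 1,4-bis(benzyloxy)-2,3-dimethoxybenzene
Conditions: BnBr (2.3 equiv), K2CO3, DMF, N2, 50 °C
Reagents that add atoms: benzyl bromide, BrCc1ccccc1
Why: Double Williamson benzylation; benzyl keeps ring B electron-rich for the later aryl shift and is removable without acid.

**Step 6**
Reactants: 9 1,4-bis(benzyloxy)-2,3-dimethoxybenzene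
Product: 10 1,4-bis(benzyloxy)-5-iodo-2,3-dimethoxybenzene
Conditions: NIS (1.0 equiv), CF3CO2H (10 mol%), MeCN, 0 °C → rt, dark
Reagents that add atoms: N-iodosuccinimide, O=C1CCC(=O)N1I
Why: Electrophilic aromatic iodination; the four-donor central ring far outruns the benzyl phenyl rings, and its two free positions are equivalent.

**Step 7**
Reactants: 8 propargyl ether; 10 aryl iodide
Product: 12 1,4-bis(benzyloxy)-2,3-dimethoxy-5-[(E)-3-(2,3,4-trimethoxyphenoxy)prop-1-en-1-yl]benzene, via alkenylboronate 11 (not isolated)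
Conditions: 8, HBpin (1.1 equiv), Cp2ZrHCl (5 mol%), Et3N (5 mol%), neat, 60 °C; then 10, PdCl2(dppf) (3 mol%), K3PO4, THF/H2O, 45 °C
Reagents that add atoms: none
Why: Zirconium-catalysed syn-hydroboration puts boron on the terminal alkyne carbon and fixes the (E)-geometry, and Suzuki–Miyaura coupling transfers the alkenyl group with retention.

**Step 8**
Reactants: 12 (E)-cinnamyl aryl ether
Product: 15 (3S,4R)-3-[2,5-bis(benzyloxy)-3,4-dimethoxyphenyl]-6,7,8-trimethoxychroman-4-ol, via alkyl-λ3-iodane 13 (not isolated), via phenonium ion 14 (not isolated)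
Conditions: (R,R)-iodane (1.1 equiv), BF3·OEt2 (20 mol%), H2O (3 equiv), CH2Cl2/CF3CH2OH 10:1, −78 → −40 °C; Et3N, then aq NaHCO3/Na2S2O3
Reagents that add atoms: water, O
Why: Proposed new method: an enantioselective carbocyclisation/1,2-aryl-shift/hydroxylation cascade in which the BF3-activated, C2-symmetric lactate reagent of trivalent iodine binds the electron-rich (E)-styrene of 12 on the Si face of the CH2-bearing carbon; ring A (its only free position ortho to the ether oxygen, para to a methoxy group) then closes ring C by anti 6-endo Friedel–Crafts attack on the benzylic carbon to give trans-13; after a half-chair flip the aryl-λ3-iodanyl hypernucleofuge is expelled by the antiperiplanar, para-methoxy-activated ring B (inversion at C3, which sets 3S) to give phenonium ion 14; water opens 14 anti at C4, the carbon whose positive charge is best stabilised (ortho oxygen and para methoxy of ring A), which completes the shift of ring B from C4 to C3 and sets the 4R carbinol trans to it; the closest known reaction types are the oxidative 1,2-aryl migration of styrenes and chalcones with trivalent iodine or Tl(NO3)3 (isoflavone synthesis), its enantioselective lactate-iodane version giving α-aryl ketones, and the aryl-iodide-catalysed 6-endo cyclisation of allyl aryl ethers to 3-fluorochromans, whereas a carbocyclisation that ends in an aryl shift and C4 hydroxylation has not been described.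

**Step 9**
Reactants: 15 bis(benzyl) ether
Product: 16 (3S,4R)-3-(2,5-dihydroxy-3,4-dimethoxyphenyl)-6,7,8-trimethoxychroman-4-ol (target)
Conditions: H2 (1 atm), Pd/C (10 wt%), pyridine (0.5 equiv), EtOAc/MeOH, rt; degassed, acid-free work-up
Reagents that add atoms: none
Why: Catalytic hydrogenolysis cleaves the two phenolic benzyl ethers, while the pyridine-moderated catalyst spares the benzylic C4–OH and keeps the medium non-acidic, so neither stereocentre is touched and no pterocarpan closure occurs.

**Compound list**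
1 | catechol | Oc1ccccc1O | starting material
2 | veratrole | COc1ccccc1OC | intermediate
3 | 3,6-dilithio-1,2-dimethoxybenzene | [Li]c1ccc([Li])c(OC)c1OC | intermediate (not isolated)
4 | tetramethyl (2,3-dimethoxy-1,4-phenylene)diboronate | COB(OC)c1ccc(B(OC)OC)c(OC)c1OC | intermediate (not isolated)
5 | 2,3-dimethoxybenzene-1,4-diol | COc1c(O)ccc(O)c1OC | intermediate
6 | 2,3,4-trimethoxyphenol | COc1ccc(O)c(OC)c1OC | intermediate
7 | propargyl bromide | C#CCBr | starting material
8 | 1,2,3-trimethoxy-4-(prop-2-yn-1-yloxy)benzene | C#CCOc1ccc(OC)c(OC)c1OC | intermediate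
9 | 1,4-bis(benzyloxy)-2,3-dimethoxybenzene | COc1c(OCc2ccccc2)ccc(OCc2ccccc2)c1OC | intermediate
10 | 1,4-bis(benzyloxy)-5-iodo-2,3-dimethoxybenzene | COc1c(OCc2ccccc2)cc(I)c(OCc2ccccc2)c1OC | intermediate
11 | 2-[(E)-3-(2,3,4-trimethoxyphenoxy)prop-1-en-1-yl]-4,4,5,5-tetramethyl-1,3,2-dioxaborolane | COc1ccc(OC/C=C/B2OC(C)(C)C(C)(C)O2)c(OC)c1OC | intermediate (not isolated)
12 | 1,4-bis(benzyloxy)-2,3-dimethoxy-5-[(E)-3-(2,3,4-trimethoxyphenoxy)prop-1-en-1-yl]benzene | COc1ccc(OC/C=C/c2cc(OCc3ccccc3)c(OC)c(OC)c2OCc2ccccc2)c(OC)c1OC | intermediate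
13 | acetoxy(aryl){(3S,4R)-4-[2,5-bis(benzyloxy)-3,4-dimethoxyphenyl]-6,7,8-trimethoxychroman-3-yl}-λ3-iodane (3,4-trans; aryl = the bis-lactate arene) | COc1cc2c(c(OC)c1OC)OC[C@@H](I(OC(C)=O)c1c(O[C@H](C)C(=O)OC)cccc1O[C@H](C)C(=O)OC)[C@@H]2c1cc(OCc2ccccc2)c(OC)c(OC)c1OCc1ccccc1 | intermediate (not isolated)
14 | phenonium ion: ring B ipso carbon bridging C3 and C4 on the face opposite the departed iodine, drawn as the 4'-oxocarbenium form, acetate counter-ion, spiro centre unspecified | COc1cc2c(c(OC)c1OC)OC[C@H]1[C@@H]2C13C=C(OCc2ccccc2)C(=[O+]C)C(OC)=C3OCc1ccccc1.CC(=O)[O-] | intermediate (not isolated)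
15 | (3S,4R)-3-[2,5-bis(benzyloxy)-3,4-dimethoxyphenyl]-6,7,8-trimethoxychroman-4-ol | COc1cc2c(c(OC)c1OC)OC[C@H](c1cc(OCc3ccccc3)c(OC)c(OC)c1OCc1ccccc1)[C@H]2O | intermediate
16 | (3S,4R)-3-(2,5-dihydroxy-3,4-dimethoxyphenyl)-6,7,8-trimethoxychroman-4-ol | COc1cc2c(c(OC)c1OC)OC[C@H](c1cc(O)c(OC)c(OC)c1O)[C@H]2O | target

**Total step count:** 9.
**Longest linear sequence:** 7 (steps 1, 2, 3, 4, 7, 8, 9). The branch 1, 2, 5, 6, 7, 8, 9 is equally long.

**Three steps most likely to fail**

**Step 8 (the proposed new step).**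
- Risks:
  - Oxidation of the para-dialkoxy arenes by the iodane instead of the alkene.
  - Attack of the 2'-benzyloxy oxygen on C3 in competition with ipso participation.
  - Proton loss from 14 to the isoflav-3-ene.
  - Modest ee.
  - The order of ring closure and water capture may be reversed without changing the product.
- Fallback, known chemistry only, sets out from 12 and comes back at 15. It keeps the same aryl shift but replaces the oxidant by a sulfonate leaving group. Shi epoxidation of 12 (D-fructose-derived ketone, KHSO5 as 2KHSO5·KHSO4·K2SO4, K2CO3 buffer, MeCN/dimethoxymethane/H2O, 0 °C) gives (2R,3R)-3-[2,5-bis(benzyloxy)-3,4-dimethoxyphenyl]-2-[(2,3,4-trimethoxyphenoxy)methyl]oxirane F1. A 6-endo epoxide–arene Friedel–Crafts cyclisation (FeBr3 10 mol%, AgOTf 30 mol%, CH2Cl2, 0 °C), with inversion at the benzylic carbon, gives (3S,4R)-trans-4-[2,5-bis(benzyloxy)-3,4-dimethoxyphenyl]-6,7,8-trimethoxychroman-3-ol F2. MsCl/Et3N converts it into the corresponding 3-methanesulfonate F3. Buffered solvolysis (acetone/H2O, NaHCO3, 40 °C) with classical anchimeric aryl assistance passes through the same phenonium ion 14 and delivers 15.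

**Step 2.**
- Risks: incomplete second lithiation, and over-oxidation of the air-sensitive hydroquinone during the peroxide step.
- Fallback sets out from 2 and comes back at 5. It installs the two oxygens by different reactions. Mono-lithiation (n-BuLi, TMEDA, Et2O, 0 °C → rt) gives 2,3-dimethoxyphenyllithium F4. B(OMe)3 gives dimethyl (2,3-dimethoxyphenyl)boronate F5, and H2O2/AcOH gives 2,3-dimethoxyphenol F6. Para-selective phenol oxidation with O2 and Co(salen) in DMF gives 2,3-dimethoxy-1,4-benzoquinone F7. Na2S2O4 in Et2O/H2O reduces it to 5.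

**Step 7.**
- Risks: slow oxidative addition of the hindered, electron-rich iodide, and ionisation of the cinnamyl aryl ether product by zerovalent palladium.
- Fallback sets out from 10, with phenol 6 as partner (step 4 is then not needed), and comes back at 12. The ether bond is made last and without palladium. Heck reaction of 10 with methyl acrylate (Pd(OAc)2, P(o-tol)3, Et3N, DMF, 90 °C) gives methyl (E)-3-[2,5-bis(benzyloxy)-3,4-dimethoxyphenyl]prop-2-enoate F8. i-Bu2AlH (CH2Cl2, −78 °C) gives (E)-3-[2,5-bis(benzyloxy)-3,4-dimethoxyphenyl]prop-2-en-1-ol F9. Mitsunobu etherification with 6 (PPh3, DIAD, THF, 0 °C) gives 12.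

**Further compounds**
F1 | step 8 | (2R,3R)-3-[2,5-bis(benzyloxy)-3,4-dimethoxyphenyl]-2-[(2,3,4-trimethoxyphenoxy)methyl]oxirane | COc1ccc(OC[C@H]2O[C@@H]2c2cc(OCc3ccccc3)c(OC)c(OC)c2OCc2ccccc2)c(OC)c1OC
F2 | step 8 | (3S,4R)-4-[2,5-bis(benzyloxy)-3,4-dimethoxyphenyl]-6,7,8-trimethoxychroman-3-ol | COc1cc2c(c(OC)c1OC)OC[C@@H](O)[C@@H]2c1cc(OCc2ccccc2)c(OC)c(OC)c1OCc1ccccc1
F3 | step 8 | (3S,4R)-4-[2,5-bis(benzyloxy)-3,4-dimethoxyphenyl]-6,7,8-trimethoxychroman-3-yl methanesulfonate | COc1cc2c(c(OC)c1OC)OC[C@@H](OS(C)(=O)=O)[C@@H]2c1cc(OCc2ccccc2)c(OC)c(OC)c1OCc1ccccc1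
F4 | step 2 | 2,3-dimethoxyphenyllithium | [Li]c1cccc(OC)c1OC
F5 | step 2 | dimethyl (2,3-dimethoxyphenyl)boronate | COB(OC)c1cccc(OC)c1OC
F6 | step 2 | 2,3-dimethoxyphenol | COc1cccc(O)c1OC
F7 | step 2 | 2,3-dimethoxy-1,4-benzoquinone | COC1=C(OC)C(=O)C=CC1=O
F8 | step 7 | methyl (E)-3-[2,5-bis(benzyloxy)-3,4-dimethoxyphenyl]prop-2-enoate | COC(=O)/C=C/c1cc(OCc2ccccc2)c(OC)c(OC)c1OCc1ccccc1
F9 | step 7 | (E)-3-[2,5-bis(benzyloxy)-3,4-dimethoxyphenyl]prop-2-en-1-ol | OC/C=C/c1cc(OCc2ccccc2)c(OC)c(OC)c1OCc1ccccc1
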